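The readings are calculated on assumed constants; noise was put on by code.

The cedar run, at 20 °C, behaved as I expected: between 6.00 h and 25.0 h target rose from 29.9 % to 33.0 % while starting material fell from 69.9 % to 66.1 %.

all flasks: starting material 20 mM
- elm: reagent 1.1 equiv; second substrate 2 equiv; temperature 35 °C; the very flask that is asked about, followed so far
- cedar: reagent 1.1 equiv; second substrate 4 equiv; temperature 20 °C; run made earlier
- flask: reagent 1.10 equiv; second substrate 2.00 equiv; temperature 35 °C; time 30 h

| run | time / h | target / % | starting material / % |
|---|---|---|---|
| elm | 2.00 | 33.0 | 66.5 |
| elm | 6.00 | 32.7 | 63.1 |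
| elm | 12.0 | 31.3 | 61.2 |
| elm | 15.0 | 29.8 | 60.5 |
| elm | 25.0 | 27.5 | 57.5 |
| cedar | 6.00 | 29.9 | 69.9 |
| cedar | 12.0 | 31.0 | 67.1 |
| cedar | 20.0 | 32.4 | 66.6 |
| cedar | 25.0 | 33.0 | 66.1 |
| cedar | 30.0 | 32.5 | 65.9 |

(each reading ± 0.5 percentage points)

1. target, in percent of the starting material first charged, at 30 h
2. the remedy with the largest gain of target, or "none" below 2 percentage points (Tuesday's / Sunday's / Wednesday's / Friday's / none)
3. target present, with what was taken out counted in, in percent of the starting material first charged, after Tuesday's
4. target present, with what was taken out counted in, in percent of the starting material first charged, after Sunday's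

- Tuesday's: at 30 h raise the temperature by 15 K, then wait 30 h
- Sunday's: at 30 h add reagent, 50.0 % of the amount charged, then wait 30 h
- Wednesday's: at 30 h take out 90 % of the target then present, then wait 30 h
- Friday's: change nothing and wait 30 h more

- removed target is counted in
- the numbers in the tables scatter with a standard deviation of 0.5 percentage points
- on the list of suspects stand: starting material + reagent <-> target; second substrate + reagent <-> second product; target <-> isomer of the product
- additions bring no volume worth counting

The elm flask looked contradictory. Between 2.00 h and 25.0 h, c(target) fell from 33.0 % to 27.5 %, yet c(starting material), from which target is made, fell too, from 66.5 % to 57.5 %. So their sum, which I called the pool, was draining: it went from 99.5 % to 85.0 %, a loss of 15 percentage points.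

I supposed that target leaks into its isomer at a rate proportional to c(target). Integrated over the run, the loss equals a constant times the mean c(target) times the time. That gave the leak constant, the first-order rate constant of the drain, 0.0208 /h. Its time, ln(2) over the constant, is 33.3 h, much longer than the 2.00 h of the first reading, by which target in elm already stood at 33.0 %. So I treated the pool as balanced at each moment. Target's share of the pool barely moved, from 33.2 % to 32.4 %. With a fixed share the pool decays exponentially, and carrying the last reading on to 30 h gave me 26.6 %.

The forecast said 26.3 %, a little below my figure. It named Wednesday's as best, with 4.5 % after Tuesday's and 27 % after Sunday's. Its ground was that the sum of the two “drains steadily”, which it read as target passing into its isomer.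

The flask gave 25.6 % at 30 h. Wednesday's came out best, with a gain of 9.8 points, and the target stood at 5.64 % after Tuesday's and 26.2 % after Sunday's.

    starting material + reagent ⇌ target (K = 59.0 /M, k = 0.790 /M/min, Ea = 44.0 kJ/mol, ΔH = −49.0 kJ/mol)
    second substrate + reagent ⇌ second product (K = 19.0 /M, k = 0.890 /M/min, Ea = 62.0 kJ/mol, ΔH = −54.0 kJ/mol)
    target ⇌ isomer of the product (K = 26.0, k = 3.60 × 10⁻⁴ /min, Ea = 113 kJ/mol, ΔH = 8.00 kJ/mol)
    (constants at 35 °C)

At 30.0 h in the flask, the step between starting material, reagent and target, taken by itself, relaxes with a half-life of 0.406 h, far shorter than the relaxation half-life of 30.9 h of the step between target and isomer, also taken by itself. The leak constant, times the 29.8 % of target at 15.0 h and times 30 h, makes 18.6 % of isomer, and the flask holds 18.8 % at 30.0 h. For the neighbour flask with 8.0 mM of starting material, at the same temperature, the leak constant over 30 h, with target taken as steady, puts isomer at about 0.624 of target. Computed, that flask holds 13.3 % of isomer and 19.1 % of target, a ratio of 0.696.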